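**Retrosynthetic overview**
1. Target ⇐ convex-face C7 isopropenylation (Pd/tin enolate, 2-bromopropene) of the cis-fused 3α,9β-diester 8-ketone.
2. ⇐ one-flask reductive α-acyloxylation of the Δ9(10)-en-8-one (CuH 1,4-hydrosilylation, then trivalent-iodine acyloxylation with 3-methylbut-2-enoic acid), setting C10 and C9.
3. ⇐ C3 by bulky-hydride reduction to the axial alcohol and Mitsunobu inversion with 3-methylbut-2-enoic acid.
4. ⇐ key step: one-carbon ring expansion of the cyclopentanone of (S)-Hajos–Parrish ketone (β-oxido carbenoid 1,2-shift of the quaternary carbon; CH(CH3) from 1,1-dibromoethane), with C4 set by kinetic protonation.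
5. Ring order: five-membered proto-ring A (2-methylcyclopentane-1,3-dione) → ring B by proline-catalysed annulation with methyl vinyl ketone → ring A expanded to six members.

Assumption: decalin compounds are numbered as eremophilanes (ring A = C1–C5 and C10, ring B = C5–C10, methyls on C4 and C5, side chain on C7), β means the face of the C5 methyl group, and hydrindane compounds keep indene numbering.

**Step 1**
Reactants: 1 2-methylcyclopentane-1,3-dione; 2 but-3-en-2-one (methyl vinyl ketone)
Product: 3 2-methyl-2-(3-oxobutyl)cyclopentane-1,3-dione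
Conditions: H2O, 20 °C, 5 d
Reagents that add atoms: none
Why: Michael addition of the enolised 1,3-dione to the vinyl ketone in water gives the achiral triketone, and no stereocentre is formed.

**Step 2**
Reactants: 3 2-methyl-2-(3-oxobutyl)cyclopentane-1,3-dione
Product: 5 (S)-7a-methyl-2,3,7,7a-tetrahydro-1H-indene-1,5(6H)-dione ((S)-Hajos–Parrish ketone), via cis ketol 4 (not isolated)
Conditions: (S)-proline (3 mol %), DMF, 16 °C; then H2SO4, DMF, 95 °C
Reagents that add atoms: none
Why: Hajos–Parrish reaction, in which the (S)-proline enamine of the side-chain ketone adds to one of the two enantiotopic ring carbonyls (intramolecular aldol) to set the quaternary carbon as S in the cis ketol, which acid then dehydrates to the enone.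

**Step 3**
Reactants: 5 (S)-Hajos–Parrish ketone
Product: 6 (7a′S)-7a′-methyl-2′,3′,7′,7a′-tetrahydrospiro[1,3-dithiane-2,5′-inden]-1′(6′H)-one
Conditions: HS(CH2)3SH (1.05 equiv), BF3·OEt2 (0.3 equiv), MeOH, 0 °C → rt
Reagents that add atoms: propane-1,3-dithiol, SCCCS
Why: Acid-catalysed thioketalisation is selective for the more basic, unhindered conjugated carbonyl over the neopentyl cyclopentanone, so the enone is masked as a base-stable 1,3-dithiane while the ring-B double bond stays in place and no stereocentre changes.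

**Step 4**
Reactants: 6 dithiane-protected (S)-Hajos–Parrish ketone
Product: 9 (4R,5R)-4β,5β-dimethyl-Δ9(10)-octalin-3-one carrying a spiro-1,3-dithiane at C8, via dibromo alkoxide 7 (not isolated), via lithium enolate 8 (not isolated)
Conditions: CH3CHBr2 (1.4 equiv), LiN(i-Pr)2 (1.4 equiv), THF, −95 °C; n-BuLi (1.5 equiv), −95 → −40 °C; AcOH, −78 °C
Reagents that add atoms: 1,1-dibromoethane, CC(Br)Br
Why: β-Oxido carbenoid ring expansion (Nozaki–Yamamoto-type 1,2-shift), in which CH3CBr2Li adds to the ketone anti to the angular methyl, Br/Li exchange gives the carbenoid, the more substituted quaternary carbon migrates to the carbenoid carbon with loss of LiBr to give the regiodefined C3=C4 enolate, and kinetic axial protonation anti to the C5 methyl sets C4 with its methyl β (cis to the C5 methyl).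

**Step 5**
Reactants: 9 ring-expanded dithiane ketone
Product: 10 (3S,4R,5R)-3β-hydroxy-4β,5β-dimethyl-Δ9(10)-octalin carrying a spiro-1,3-dithiane at C8
Conditions: LiBH(s-Bu)3, THF, −78 °C; then NaOH, H2O2, 0 °C
Reagents that add atoms: none
Why: Bulky-hydride reduction, in which axial attack at C3 is blocked by the syn-axial C5 methyl, so the hydride enters equatorially and gives the axial 3β-alcohol.

**Step 6**
Reactants: 10 axial 3β-alcohol
Product: 11 (3R,4R,5R)-3α-(3-methylbut-2-enoyloxy)-4β,5β-dimethyl-Δ9(10)-octalin carrying a spiro-1,3-dithiane at C8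
Conditions: 3-methylbut-2-enoic acid, PPh3, DIAD, PhMe, 0 °C → rt
Reagents that add atoms: 3-methylbut-2-enoic acid, CC(C)=CC(=O)O
Why: Mitsunobu reaction, in which SN2 displacement of the activated axial oxygen by the carboxylate inverts C3 and installs the equatorial 3α-ester in one operation.

**Step 7**
Reactants: 11 3α-ester dithiane
Product: 12 (3R,4R,5R)-3α-(3-methylbut-2-enoyloxy)-4β,5β-dimethyl-Δ9(10)-octalin-8-one
Conditions: PhI(OCOCF3)2, MeCN–H2O (9:1), 0 °C
Reagents that add atoms: water, O
Why: Oxidative dethioketalisation with a trivalent-iodine reagent in wet acetonitrile releases the conjugated ketone without touching the electron-poor ester double bond or any stereocentre.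

**Step 8**
Reactants: 12 3α-ester enone
Product: 14 (3R,4R,5R,9R,10S)-3α,9β-bis(3-methylbut-2-enoyloxy)-4β,5β-dimethyl-10βH-decalin-8-one, via silyl enol ether 13 (not isolated)
Conditions: [(Ph3P)CuH]6 (1 mol %), PhMe2SiH (1.15 equiv), PhMe, rt; then PhIO (1.3 equiv), 3-methylbut-2-enoic acid (2.6 equiv), 4 Å MS, BF3·OEt2 (20 mol %), CH2Cl2, −40 → 0 °C
Reagents that add atoms: 3-methylbut-2-enoic acid, CC(C)=CC(=O)O
Why: Proposed new method: one-flask reductive α-acyloxylation of an enone with a free carboxylic acid, in which [(Ph3P)CuH]6/PhMe2SiH first effects the known copper hydride 1,4-hydrosilylation (hydride adds to C10 on the face of the C5 methyl, giving the cis-fused silyl enol ether with the double bond fixed at C8=C9), and the trivalent-iodine dicarboxylate formed in situ from PhIO and the acid then exchanges silicon for iodine on the enol oxygen and delivers a carboxylate ligand to C9 on the exposed convex β face with loss of PhI, so that C10 (β-H) and C9 (β-ester, also the thermodynamic equatorial epimer) are set together; the closest known reactions are Rubottom-type oxidation of silyl enol ethers with lead tetracarboxylates and iodine-mediated α-acetoxylation or α-tosyloxylation of ketones.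

**Step 9**
Reactants: 14 cis-fused diester ketone
Product: 17 (3R,4R,5R,7R,9R,10S)-3α,9β-bis(3-methylbut-2-enoyloxy)-10βH-eremophil-11-en-8-one (target), via trimethylsilyl enol ether 15 (not isolated), via tin enolate 16 (not isolated)
Conditions: LiN(SiMe3)2, Me3SiCl, THF, −78 °C; then Bu3SnF (1.1 equiv), PdCl2[P(o-tolyl)3]2 (3 mol %), 2-bromopropene, PhMe, 80 °C
Reagents that add atoms: 2-bromopropene, CC(Br)=C
Why: Kinetic deprotonation occurs at C7, away from the acyloxy-bearing C9 as for other α-oxygenated ketones, and in situ silylation fixes the C7=C8 enol ether; fluoride-driven transfer to tin and a Migita-type palladium-catalysed enolate alkenylation then form the C7–C11 bond on the convex β face, which is also the thermodynamically preferred equatorial position, under conditions free of base that could conjugate the new double bond.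

**Compound list**
1 | 2-methylcyclopentane-1,3-dione | CC1C(=O)CCC1=O | starting material
2 | but-3-en-2-one (methyl vinyl ketone) | CC(=O)C=C | starting material
3 | 2-methyl-2-(3-oxobutyl)cyclopentane-1,3-dione | CC(=O)CCC1(C)C(=O)CCC1=O | intermediate
4 | (3aS,7aS)-3a-hydroxy-7a-methylhexahydro-1H-indene-1,5(4H)-dione (cis ketol; not isolated) | O=C1CC[C@@]2(C)[C@](O)(CCC2=O)C1 | intermediate
5 | (S)-7a-methyl-2,3,7,7a-tetrahydro-1H-indene-1,5(6H)-dione ((S)-Hajos–Parrish ketone) | O=C1CC[C@@]2(C)C(CCC2=O)=C1 | intermediate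
6 | (7a′S)-7a′-methyl-2′,3′,7′,7a′-tetrahydrospiro[1,3-dithiane-2,5′-inden]-1′(6′H)-one (enone carbonyl of 5 as 1,3-dithiane) | C[C@]12CCC3(SCCCS3)C=C1CCC2=O | intermediate
7 | lithium alkoxide of the 1,1-dibromoethyl adduct at the ketone carbon of 6 (oxygen β, cis to the angular methyl; CBr2CH3 α; not isolated) | C[C@]12CCC3(SCCCS3)C=C1CC[C@@]2([O-])C(C)(Br)Br.[Li+] | intermediate
8 | lithium enolate of 9 (O–Li on C3, C3=C4 double bond; not isolated) | C[C@]12CCC3(SCCCS3)C=C1CCC([O-])=C2C.[Li+] | intermediate
9 | (4R,5R)-4β,5β-dimethyl-Δ9(10)-octalin-3-one carrying a spiro-1,3-dithiane at C8 | C[C@]12CCC3(SCCCS3)C=C1CCC(=O)[C@@H]2C | intermediate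
10 | (3S,4R,5R)-3β-hydroxy-4β,5β-dimethyl-Δ9(10)-octalin carrying a spiro-1,3-dithiane at C8 | C[C@]12CCC3(SCCCS3)C=C1CC[C@H](O)[C@@H]2C | intermediate
11 | (3R,4R,5R)-3α-(3-methylbut-2-enoyloxy)-4β,5β-dimethyl-Δ9(10)-octalin carrying a spiro-1,3-dithiane at C8 | C[C@]12CCC3(SCCCS3)C=C1CC[C@@H](OC(=O)C=C(C)C)[C@@H]2C | intermediate
12 | (3R,4R,5R)-3α-(3-methylbut-2-enoyloxy)-4β,5β-dimethyl-Δ9(10)-octalin-8-one | C[C@]12CCC(=O)C=C1CC[C@@H](OC(=O)C=C(C)C)[C@@H]2C | intermediate
13 | cis-fused (10βH) dimethyl(phenyl)silyl enol ether of the C8 ketone (C8=C9) carrying the 3α-ester (not isolated) | C1C[C@@]2(C)[C@H](CC[C@@H](OC(=O)C=C(C)C)[C@@H]2C)C=C1O[Si](C)(C)c3ccccc3 | intermediate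
14 | (3R,4R,5R,9R,10S)-3α,9β-bis(3-methylbut-2-enoyloxy)-4β,5β-dimethyl-10βH-decalin-8-one | C1C[C@@]2(C)[C@H](CC[C@@H](OC(=O)C=C(C)C)[C@@H]2C)[C@@H](OC(=O)C=C(C)C)C1=O | intermediate
15 | trimethylsilyl enol ether of 14 (C7=C8; not isolated) | C1[C@@]2(C)[C@H](CC[C@@H](OC(=O)C=C(C)C)[C@@H]2C)[C@@H](OC(=O)C=C(C)C)C(O[Si](C)(C)C)=C1 | intermediate
16 | tributylstannyl enolate of 14 (C7=C8, O-bound form drawn; not isolated) | C1[C@@]2(C)[C@H](CC[C@@H](OC(=O)C=C(C)C)[C@@H]2C)[C@@H](OC(=O)C=C(C)C)C(O[Sn](CCCC)(CCCC)CCCC)=C1 | intermediate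
17 | (3R,4R,5R,7R,9R,10S)-3α,9β-bis(3-methylbut-2-enoyloxy)-10βH-eremophil-11-en-8-one = (1R,3R,4aR,5R,6R,8aS)-4a,5-dimethyl-2-oxo-3-(prop-1-en-2-yl)decahydronaphthalene-1,6-diyl bis(3-methylbut-2-enoate) (CNP0264508.1) | C=C(C)[C@H]1C[C@@]2(C)[C@H](CC[C@@H](OC(=O)C=C(C)C)[C@@H]2C)[C@@H](OC(=O)C=C(C)C)C1=O | target

**Total step count:** 9. **Longest linear sequence:** 9 steps (1/2 → 17).

**Steps most likely to fail**

Step 8 (the proposed new step). The free acid or BF3 may protodesilylate 13 before acyloxylation, giving the cis ketone without the C9 oxygen. The iodine reagent may also dimerise the enol ether. Any 9α-ester can be equilibrated to the equatorial 9β-epimer with Et3N. The fallback uses known chemistry only, sets out from 12 and returns at 14. Run only the CuH hydrosilylation ([(Ph3P)CuH]6, PhMe2SiH) and isolate silyl enol ether 13 by filtration through basic alumina. Epoxidise it from the convex face with mCPBA/NaHCO3 in CH2Cl2 at 0 °C (Rubottom oxidation) and remove silicon with citric acid in MeOH to give the 9β-hydroxy ketone F1. Esterify with 3-methylbut-2-enoyl chloride, pyridine and DMAP to reach 14.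

Step 4. The bulky, basic CH3CBr2Li may enolise the hindered neopentyl ketone of 6 instead of adding. The route also needs the quaternary carbon, not the CH2 carbon, to migrate. The fallback sets out from 6 and returns at 9, replacing the lithium gem-dibromo carbenoid by a less basic sulfinyl carbanion and a magnesium carbenoid. Add lithiated 1-chloroethyl 4-methylphenyl sulfoxide (LiN(i-Pr)2, THF, −78 °C) to 6 and isolate the adduct, the α-chloro-β-hydroxy sulfoxide F2. Treat it with t-BuMgCl and then i-PrMgCl (sulfoxide–magnesium exchange, −78 → 0 °C) to trigger the same 1,2-shift of the more substituted carbon. Quench the magnesium enolate with AcOH at −78 °C to give 9.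

Step 9. Enolisation may occur toward C9, the amide base may attack the α-acyloxy ketone, and the tin enolate coupling may be slow on the hindered cis-decalin. The fallback sets out from 14 and returns at 17, forming the C7–C11 bond by aldol addition and dehydration instead of cross-coupling. Treat silyl enol ether 15 (prepared as in step 9) with acetone and TiCl4 in CH2Cl2 at −78 °C (Mukaiyama aldol, convex-face attack) to give the 7β-(2-hydroxypropan-2-yl) ketone F3. Dehydrate the tertiary alcohol under kinetic conditions (SOCl2, pyridine, 0 °C) to the isopropenyl compound 17, separating any conjugated isopropylidene isomer.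

**Further compounds**
F1 | step 8 | (3R,4R,5R,9R,10S)-9β-hydroxy-3α-(3-methylbut-2-enoyloxy)-4β,5β-dimethyl-10βH-decalin-8-one | C1C[C@@]2(C)[C@H](CC[C@@H](OC(=O)C=C(C)C)[C@@H]2C)[C@@H](O)C1=O
F2 | step 4 | adduct of 6 with 1-chloroethyl 4-methylphenyl sulfoxide: tertiary alcohol (OH β) bearing an α 1-chloro-1-(4-methylphenylsulfinyl)ethyl group (mixture at the side-chain carbon and sulfur) | C[C@]12CCC3(SCCCS3)C=C1CC[C@@]2(O)C(C)(Cl)S(=O)c4ccc(C)cc4
F3 | step 9 | (3R,4R,5R,7R,9R,10S)-7β-(2-hydroxypropan-2-yl)-3α,9β-bis(3-methylbut-2-enoyloxy)-4β,5β-dimethyl-10βH-decalin-8-one | CC(C)(O)[C@H]1C[C@@]2(C)[C@H](CC[C@@H](OC(=O)C=C(C)C)[C@@H]2C)[C@@H](OC(=O)C=C(C)C)C1=O
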